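## The problem

The target, (2S)-2-phenyl-9-[(2Z)-3-phenylprop-2-enoyl]-1,5,9-triazacyclotridecan-4-one, is a single 13-membered ring. A spermidine chain (N1–C13–C12–C11–C10–N9–C8–C7–C6–N5) is bridged by a 3-phenylpropanoyl unit (C2–C3–C4), with N5 closing the lactam and N1 the benzylic amine. No second ring or quaternary centre preorganises the chain, so the ring must come from a true macrocyclisation, and the choice of the closing bond is the central decision. The three nitrogens end in three different states (N1 a free secondary amine, N5 a secondary lactam nitrogen, N9 a tertiary amide) and must be kept apart throughout. C2 is the only stereocentre and nothing in the molecule can induce it, so it is best bought as (S)-β-phenylalanine; it is not enolisable, but it lies β to the C4 carbonyl and can be scrambled by retro-aza-Michael loss of N1 under strong base or long heating. The fragile group is the (Z)-cinnamoyl amide on N9, the less stable geometrical isomer, which is isomerised by light, radicals, reversible thiolate addition and strong acid and is easily hydrogenated; it must be installed late and after every thiol step. The route is opened by the fact that N9 is the one nitrogen that ends acylated. It can travel as a 2-nitrobenzenesulfonamide, whose acidic N–H allows alkylation by the primary carbon C10 under Mitsunobu conditions, and whose removal by thiolate uncovers exactly the nitrogen to be cinnamoylated; C10 hangs on a four-carbon chain from N1, which as a carbamate cannot compete for it.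

## Retrosynthesis

**Target 19 back to alkyne 17.** No skeletal bond is cut in the first two moves. The free N1–H of 19 is masked as the tert-butyl carbamate 18, and the Z-alkene of 18 is traced to the alkyne of 17. Acylating N9 directly with a Z-cinnamoyl donor was set aside because activated Z-cinnamates isomerise through reversible addition of the nucleophilic additives used in coupling. Syn addition of H2 to an alkyne fixes the geometry by mechanism. Precursor 17 carries no alkene geometry. The forward steps must stop at the alkene, and the final acidolysis must not turn Z into E.

**Alkynamide 17 to amine 15 and acid 16.** The N9–C(=O) bond is cut. In 15 the only basic N–H is N9, since N1 is a carbamate and N5 an amide, so no selectivity question arises. Phenylpropiolic acid 16 is a shelf reagent. The coupling must avoid conjugate addition of the amine to the activated ynoate.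

**Amine 15 through sulfonamide 14 to alcohol 13 (key disconnection).** After the nosyl group is put back on N9 (14), the N9–C10 bond is cut, which opens the ring to the hydroxy sulfonamide 13.
- Against lactamisation at C4–N5: that would need a third orthogonal protecting group for N9 and would activate a β-amino acid that can eliminate.
- Against closure at N1–C13: that would alkylate the hindered benzylic nitrogen.
- Against the mirror cut N9–C8: the activated carbon would sit three atoms from the N5 amide, whose oxygen could close a six-membered oxazine. On the butyl side the only neighbour is the N1 carbamate.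

Precursor 13 is acyclic and is assembled from two pieces by one amide bond. The forward reaction must favour 13-membered closure over dimerisation.

**Alcohol 13 through silyl ether 12 to acid 8 and amine 11.** The hydroxyl is carried as its TBS ether 12 so that it stays silent during carbamate formation, saponification and coupling. The C4–N5 amide bond is then cut, giving the β-amino acid 8 and the mono-nosylated diamine 11. This is the most convergent cut of the chain, and the stereocentre is β to the activated carbonyl, so coupling cannot racemise it.

**Amine 11 to propane-1,3-diamine 9 and 2-nitrobenzenesulfonyl chloride 10.** One N–S bond is cut. The symmetry of 9 makes monosulfonylation a purely statistical problem, which an excess of the cheap diamine solves.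

**Acid 8 back to (S)-β-phenylalanine 1.** Acid 8 comes from ester 7, and removal of the Boc group leads to the secondary amine 6. The N1–C13 bond of 6 is cut by reductive amination between the amino ester (handled as its hydrochloride 2) and aldehyde 3. This is preferred over alkylation with 4-bromobutan-1-ol, which cyclises to tetrahydrofuran under base and invites double alkylation. Ester 2 is the methyl ester hydrochloride of 1, which brings C2 with the correct configuration. Aldehyde 3 is taken as a purchased reagent; should it have to be made, it is one oxidation away from the mono-TBS ether of butane-1,4-diol.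

## Roads not taken

**Alternative 1:** The cut runs through the cinnamoyl unit: the N9–C(=O) and C(=O)–Cα bonds are both disconnected, leaving the N9–H macrocycle 15 of the present route, CO and (Z)-β-bromostyrene A1. Forward, Pd(OAc)2 with Xantphos under CO would take A1 through oxidative addition to zerovalent palladium, CO insertion and aminolysis of the acylpalladium species by 15. The product is the N1-Boc Z-cinnamamide A2, identical in structure with 18.
- Merits: one step in place of two, no hydrogenation and so no over-reduction, and oxidative addition of a vinyl bromide retains the alkene geometry.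
- Weak points: A1 has its β-hydrogen anti to bromine and loses HBr to the alkyne readily under the amine base the reaction needs. It is rarely at hand as a pure Z isomer. The Z-styryl and Z-acyl palladium intermediates may drift towards E before a hindered secondary amine captures the acyl group. CO handling is added.
- Comparison: this competes with steps 10 and 11, not with the ring construction. It is better by one step and free of over-reduction. Against that, the chosen plan has a geometry-defining event that is stereospecific by mechanism and uses only shelf reagents.

**Alternative 2:** The C4–N5 amide is made by transamidation. The precursor is the nine-membered lactam A3, in which C4 is bound to N9 and N9 carries the 3-aminopropyl arm. Forward, KNH(CH2)3NH2 or plain heating lets the terminal amine attack the lactam carbonyl through a six-membered tetrahedral intermediate, which expels N9 and grows the ring by four atoms to the bare macrocycle A4.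
- Merits: the step is driven thermodynamically (relief of medium-ring strain, tertiary amide exchanged for a secondary one), needs no high dilution and no protecting group on the spermidine part.
- Weak points: A3 must first be made, and closing a nine-membered β-amino lactam is harder than closing thirteen. The strongly basic amide reagent can deprotonate C3 and expel N1, a retro-aza-Michael opening whose reversal would erode C2. A4 carries two secondary amines, N1 and N9, told apart only by the steric shielding of benzylic N1, so N9-selective acylation is a matter of degree.
- Comparison: this road is better in ring-forming thermodynamics and protecting-group count. The chosen plan offers explicit differentiation of N1 (Boc) and N9 (nosyl) and a near-neutral closure that cannot touch C2. The Z-cinnamoyl problem is left unsolved and would need steps 10 and 11 anyway.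

**Alternative 3:** The N1–C2 bond is cut. The precursor is the achiral E-cinnamoyl imide A5, with N5 carrying both the cinnamoyl and a Boc group, N9 a Boc group and N1 a free primary amine. Forward, a chiral bis(oxazoline) complex of Mg(NTf2)2 would chelate the N-acyl carbamate while the primary amine adds to the β-carbon, closing the ring and setting C2 in one event to give A6.
- Merits: biomimetic, the shortest road, and the stereocentre is created catalytically from achiral material.
- Weak points: the free primary amine binds the magnesium centre better than the imide does, so turnover and a tight chiral environment are doubtful. The imide is activated enough for racemic background addition and for attack at either imide carbonyl (acyl transfer) instead of the β-carbon. Facial control through a 13-membered transition state with a flexible tether has no close analogy. The β-amino imide product can revert. Both Boc groups later fall together, leaving N1 and N9 again separated only by sterics.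
- Comparison: if it worked it would be clearly superior in step count. The chosen plan sets certainty against it: C2 comes with defined configuration from 1, and every step has close precedent.

Key step: step 8

Step 1
Reactants: 1 (3S)-3-amino-3-phenylpropanoic acid
Product: 2 methyl (3S)-3-amino-3-phenylpropanoate hydrochloride
Conditions: SOCl2, MeOH, 0 °C to reflux
Reagents that add atoms: methanol, CO; thionyl chloride, O=S(Cl)Cl (source of the chloride of the salt)
Why: Acid-mediated esterification with HCl generated from SOCl2 in methanol; the amine is protected as its ammonium salt and the stereocentre is not involved.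

Step 2
Reactants: 2 methyl (3S)-3-amino-3-phenylpropanoate hydrochloride; 3 4-[(tert-butyldimethylsilyl)oxy]butanal
Product: 6 methyl (3S)-3-({4-[(tert-butyldimethylsilyl)oxy]butyl}amino)-3-phenylpropanoate, via free amino ester 4 (not isolated), via aldimine 5 (not isolated)
Conditions: Et3N (1 equiv), 3 (1.0 equiv), NaBH(OAc)3, ClCH2CH2Cl, rt
Reagents that add atoms: none
Why: Direct reductive amination: the liberated amine condenses with the aldehyde and the aldimine is reduced in situ by the mild acyloxyborohydride, which leaves ester and silyl ether alone. The α-branched benzylic nitrogen of the product is too hindered for a second alkylation with one equivalent of aldehyde.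

Step 3
Reactants: 6 methyl (3S)-3-({4-[(tert-butyldimethylsilyl)oxy]butyl}amino)-3-phenylpropanoate
Product: 7 methyl (3S)-3-[(tert-butoxycarbonyl){4-[(tert-butyldimethylsilyl)oxy]butyl}amino]-3-phenylpropanoate
Conditions: Boc2O (2 equiv), THF, 50 °C
Reagents that add atoms: di-tert-butyl dicarbonate, CC(C)(C)OC(=O)OC(=O)OC(C)(C)C
Why: Carbamate formation at the secondary amine; gentle heating answers the steric hindrance, and the absence of strong base keeps retro-aza-Michael loss of N1 out of reach.

Step 4
Reactants: 7 methyl (3S)-3-[(tert-butoxycarbonyl){4-[(tert-butyldimethylsilyl)oxy]butyl}amino]-3-phenylpropanoate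
Product: 8 (3S)-3-[(tert-butoxycarbonyl){4-[(tert-butyldimethylsilyl)oxy]butyl}amino]-3-phenylpropanoic acid
Conditions: LiOH, THF–MeOH–H2O, 0 °C to rt; then 1 M HCl to pH 4 at 0 °C
Reagents that add atoms: lithium hydroxide, [Li+].[OH-]
Why: Saponification of the methyl ester; the Boc carbamate and the primary TBS ether are stable to hydroxide at or below room temperature, and the cold, brief acidification spares both.

Step 5
Reactants: 9 propane-1,3-diamine; 10 2-nitrobenzenesulfonyl chloride
Product: 11 N-(3-aminopropyl)-2-nitrobenzenesulfonamide
Conditions: 9 (8 equiv), CH2Cl2, 0 °C, slow addition of 10; aqueous wash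
Reagents that add atoms: none
Why: Sulfonamide formation under statistical control: the large excess of diamine and slow addition of the chloride favour monosulfonylation, and the excess diamine also takes up the HCl and is washed out with water.

Step 6
Reactants: 8 (3S)-3-[(tert-butoxycarbonyl){4-[(tert-butyldimethylsilyl)oxy]butyl}amino]-3-phenylpropanoic acid; 11 N-(3-aminopropyl)-2-nitrobenzenesulfonamide
Product: 12 tert-butyl N-{4-[(tert-butyldimethylsilyl)oxy]butyl}-N-[(1S)-3-({3-[(2-nitrophenyl)sulfonylamino]propyl}amino)-3-oxo-1-phenylpropyl]carbamate
Conditions: EDC·HCl, HOBt, CH2Cl2, 0 °C to rt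
Reagents that add atoms: none
Why: Carbodiimide amide coupling through the HOBt active ester; the primary amine far outruns the sulfonamide N–H as nucleophile, and the stereocentre lies β to the activated carbonyl, so no oxazolone pathway can racemise it.

Step 7
Reactants: 12 tert-butyl N-{4-[(tert-butyldimethylsilyl)oxy]butyl}-N-[(1S)-3-({3-[(2-nitrophenyl)sulfonylamino]propyl}amino)-3-oxo-1-phenylpropyl]carbamate
Product: 13 tert-butyl N-(4-hydroxybutyl)-N-[(1S)-3-({3-[(2-nitrophenyl)sulfonylamino]propyl}amino)-3-oxo-1-phenylpropyl]carbamate
Conditions: Bu4NF, THF, 0 °C to rt
Reagents that add atoms: none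
Why: Fluoride-induced desilylation driven by the strong Si–F bond; carbamate, amide and nitroarenesulfonamide are inert to fluoride at this temperature.

Step 8
Reactants: 13 tert-butyl N-(4-hydroxybutyl)-N-[(1S)-3-({3-[(2-nitrophenyl)sulfonylamino]propyl}amino)-3-oxo-1-phenylpropyl]carbamate
Product: 14 tert-butyl (2S)-9-[(2-nitrophenyl)sulfonyl]-4-oxo-2-phenyl-1,5,9-triazacyclotridecane-1-carboxylate
Conditions: PPh3, DIAD, THF–toluene, about 2 mM (slow addition of 13), rt
Reagents that add atoms: none
Why: PPh3 and DIAD form a betaine that is protonated by the acidic sulfonamide N9–H and passes phosphorus to the C10 hydroxyl; the ion pair of alkoxyphosphonium and sulfonamidate then collapses by intramolecular SN2 attack of N9 on C10 with loss of triphenylphosphine oxide. The closest known reaction type is the Fukuyama–Mitsunobu alkylation of 2-nitrobenzenesulfonamides, here in its ring-closing form as used for macrocyclic polyamines. The 13-membered ring closes in a 13-exo-tet mode, the leaving oxygen lying outside the ring. No stereocentre is formed: C10 is an unsubstituted primary carbon, and C2 is remote and not acidic, so the S configuration brought in with 1 passes through unchanged. Site selectivity for N9 over N5 and N1 follows from acidity, since only the sulfonamide can enter the Mitsunobu cycle while N5 is a neutral secondary amide and N1 a tertiary carbamate. Ring closure is favoured over dimerisation by slow addition of 13 into excess reagent at high dilution. Capture of C10 in a small ring is not expected, because the only internal nucleophile nearby is the Boc carbonyl, which would need a seven-membered transition state. The tertiary carbamate at N1 and the secondary amide at C4–N5 also restrict the chain and help bring its ends together.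

Step 9
Reactants: 14 tert-butyl (2S)-9-[(2-nitrophenyl)sulfonyl]-4-oxo-2-phenyl-1,5,9-triazacyclotridecane-1-carboxylate
Product: 15 tert-butyl (2S)-4-oxo-2-phenyl-1,5,9-triazacyclotridecane-1-carboxylate
Conditions: PhSH, K2CO3, MeCN, rt
Reagents that add atoms: none
Why: Fukuyama deprotection: thiophenolate adds at the sulfonyl-bearing ring carbon to give a Meisenheimer complex that collapses with loss of SO2 and release of the N9 amine. It is placed before any Michael acceptor is present, and Boc and lactam are inert.

Step 10
Reactants: 15 tert-butyl (2S)-4-oxo-2-phenyl-1,5,9-triazacyclotridecane-1-carboxylate; 16 3-phenylprop-2-ynoic acid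
Product: 17 tert-butyl (2S)-4-oxo-2-phenyl-9-(3-phenylprop-2-ynoyl)-1,5,9-triazacyclotridecane-1-carboxylate
Conditions: EDC·HCl, HOBt, CH2Cl2, 0 °C to rt
Reagents that add atoms: none
Why: Carbodiimide amide coupling at the only basic nitrogen, N9; low temperature and the absence of added amine base keep conjugate addition to the phenyl-capped ynoate in check.

Step 11
Reactants: 17 tert-butyl (2S)-4-oxo-2-phenyl-9-(3-phenylprop-2-ynoyl)-1,5,9-triazacyclotridecane-1-carboxylate
Product: 18 tert-butyl (2S)-4-oxo-2-phenyl-9-[(2Z)-3-phenylprop-2-enoyl]-1,5,9-triazacyclotridecane-1-carboxylate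
Conditions: H2 (1 atm), Pd/CaCO3 poisoned with Pb(OAc)2, quinoline, EtOAc, rt, dark, stopped after one equivalent of H2
Reagents that add atoms: none
Why: Lindlar semi-hydrogenation: both hydrogens are delivered to one face of the adsorbed alkyne, so the Z-alkene results by mechanism. Lead and quinoline slow alkene adsorption and so hold back over-reduction and isomerisation.

Step 12
Reactants: 18 tert-butyl (2S)-4-oxo-2-phenyl-9-[(2Z)-3-phenylprop-2-enoyl]-1,5,9-triazacyclotridecane-1-carboxylate
Product: 19 (2S)-2-phenyl-9-[(2Z)-3-phenylprop-2-enoyl]-1,5,9-triazacyclotridecan-4-one
Conditions: CF3CO2H–CH2Cl2 (1:4), 0 °C, dark; then aq. NaHCO3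
Reagents that add atoms: none
Why: Acidolysis of the tert-butyl carbamate by loss of the tert-butyl cation and decarboxylation; short exposure in the cold and dark is chosen to leave the Z-alkene and C2 untouched, and basic work-up frees N1.

## Compound list

1 | (3S)-3-amino-3-phenylpropanoic acid, (S)-β-phenylalanine | N[C@@H](CC(=O)O)c1ccccc1 | starting material
2 | methyl (3S)-3-amino-3-phenylpropanoate hydrochloride | COC(=O)C[C@@H](c1ccccc1)N.Cl | intermediate
3 | 4-[(tert-butyldimethylsilyl)oxy]butanal | O=CCCCO[Si](C)(C)C(C)(C)C | starting material
4 | methyl (3S)-3-amino-3-phenylpropanoate | COC(=O)C[C@@H](c1ccccc1)N | intermediate (not isolated)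
5 | methyl (3S)-3-({(E)-4-[(tert-butyldimethylsilyl)oxy]butylidene}amino)-3-phenylpropanoate | COC(=O)C[C@@H](c1ccccc1)/N=C/CCCO[Si](C)(C)C(C)(C)C | intermediate (not isolated)
6 | methyl (3S)-3-({4-[(tert-butyldimethylsilyl)oxy]butyl}amino)-3-phenylpropanoate | COC(=O)C[C@@H](c1ccccc1)NCCCCO[Si](C)(C)C(C)(C)C | intermediate
7 | methyl (3S)-3-[(tert-butoxycarbonyl){4-[(tert-butyldimethylsilyl)oxy]butyl}amino]-3-phenylpropanoate | COC(=O)C[C@@H](c1ccccc1)N(CCCCO[Si](C)(C)C(C)(C)C)C(=O)OC(C)(C)C | intermediate
8 | (3S)-3-[(tert-butoxycarbonyl){4-[(tert-butyldimethylsilyl)oxy]butyl}amino]-3-phenylpropanoic acid | OC(=O)C[C@@H](c1ccccc1)N(CCCCO[Si](C)(C)C(C)(C)C)C(=O)OC(C)(C)C | intermediate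
9 | propane-1,3-diamine | NCCCN | starting material
10 | 2-nitrobenzenesulfonyl chloride | O=S(=O)(Cl)c1ccccc1[N+](=O)[O-] | starting material
11 | N-(3-aminopropyl)-2-nitrobenzenesulfonamide | NCCCNS(=O)(=O)c1ccccc1[N+](=O)[O-] | intermediate
12 | tert-butyl N-{4-[(tert-butyldimethylsilyl)oxy]butyl}-N-[(1S)-3-({3-[(2-nitrophenyl)sulfonylamino]propyl}amino)-3-oxo-1-phenylpropyl]carbamate | O=C(C[C@@H](c1ccccc1)N(CCCCO[Si](C)(C)C(C)(C)C)C(=O)OC(C)(C)C)NCCCNS(=O)(=O)c1ccccc1[N+](=O)[O-] | intermediate
13 | tert-butyl N-(4-hydroxybutyl)-N-[(1S)-3-({3-[(2-nitrophenyl)sulfonylamino]propyl}amino)-3-oxo-1-phenylpropyl]carbamate | OCCCCN(C(=O)OC(C)(C)C)[C@H](c1ccccc1)CC(=O)NCCCNS(=O)(=O)c1ccccc1[N+](=O)[O-] | intermediate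
14 | tert-butyl (2S)-9-[(2-nitrophenyl)sulfonyl]-4-oxo-2-phenyl-1,5,9-triazacyclotridecane-1-carboxylate | O=C1C[C@@H](c2ccccc2)N(C(=O)OC(C)(C)C)CCCCN(S(=O)(=O)c2ccccc2[N+](=O)[O-])CCCN1 | intermediate
15 | tert-butyl (2S)-4-oxo-2-phenyl-1,5,9-triazacyclotridecane-1-carboxylate | O=C1C[C@@H](c2ccccc2)N(C(=O)OC(C)(C)C)CCCCNCCCN1 | intermediate
16 | 3-phenylprop-2-ynoic acid, phenylpropiolic acid | OC(=O)C#Cc1ccccc1 | starting material
17 | tert-butyl (2S)-4-oxo-2-phenyl-9-(3-phenylprop-2-ynoyl)-1,5,9-triazacyclotridecane-1-carboxylate | O=C1C[C@@H](c2ccccc2)N(C(=O)OC(C)(C)C)CCCCN(C(=O)C#Cc2ccccc2)CCCN1 | intermediate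
18 | tert-butyl (2S)-4-oxo-2-phenyl-9-[(2Z)-3-phenylprop-2-enoyl]-1,5,9-triazacyclotridecane-1-carboxylate | O=C1C[C@@H](c2ccccc2)N(C(=O)OC(C)(C)C)CCCCN(C(=O)/C=C\c2ccccc2)CCCN1 | intermediate
19 | (2S)-2-phenyl-9-[(2Z)-3-phenylprop-2-enoyl]-1,5,9-triazacyclotridecan-4-one | O=C1C[C@@H](c2ccccc2)NCCCCN(C(=O)/C=C\c2ccccc2)CCCN1 | target

## Step count and risks

Total step count: 12. Longest linear sequence: 11 steps (1 to 19 through steps 1 to 4 and 6 to 12); step 5 is a one-step side branch.

**Step 8 (key step).** Intermolecular alkylation may outrun the 13-membered closure and lead to cyclodimers and oligomers. If attack by the sulfonamidate is slow, the alkoxyphosphonium ion may instead alkylate the reduced azodicarboxylate. Fallback: the leaving group is made in a separate step and the ring is closed by base-mediated alkylation without redox reagents, which allows heating and long addition times. From 13, CBr4 and PPh3 in CH2Cl2 at 0 °C should give the primary bromide tert-butyl N-(4-bromobutyl)-N-[(1S)-3-({3-[(2-nitrophenyl)sulfonylamino]propyl}amino)-3-oxo-1-phenylpropyl]carbamate F1. Slow addition of F1 to Cs2CO3 and Bu4NI in MeCN at 60 °C under high dilution should close N9–C10 through the caesium sulfonamide and return to the route at 14.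

**Step 11.** Hydrogenation may run on to the saturated 3-phenylpropanoyl amide. The Z-alkene may isomerise to E on the metal surface. The catalyst may stall on sulfur residues carried over from step 9. Fallback: the Z-alkene is built by olefination instead of reduction. From 15, coupling with (diphenoxyphosphoryl)acetic acid (EDC·HCl, HOBt, CH2Cl2) should give the phosphonoacetamide tert-butyl (2S)-9-[2-(diphenoxyphosphoryl)acetyl]-4-oxo-2-phenyl-1,5,9-triazacyclotridecane-1-carboxylate F2. An Ando-type Z-selective Horner–Wadsworth–Emmons reaction of F2 with benzaldehyde (NaH, THF, −78 °C) should then return to the route at 18, the diaryl phosphonate favouring fast elimination from the kinetically formed adduct.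

**Step 12.** Protonation of the cinnamamide in strong acid lowers the barrier to rotation about the alkene and may leak Z into E. The tert-butyl cation may also alkylate the electron-rich alkene or the free amine. Fallback: the last two steps are run in reverse order so that the Z-alkene is formed last and never meets acid. From 17, CF3CO2H in CH2Cl2 followed by NaHCO3 should give the amino alkynamide (2S)-2-phenyl-9-(3-phenylprop-2-ynoyl)-1,5,9-triazacyclotridecan-4-one F3. Semi-hydrogenation of F3 over Pd/CaCO3 poisoned with Pb(OAc)2, the free amine being a tolerated catalyst modifier, should return directly to 19.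

**Step 5.** Double sulfonylation of the diamine and incomplete separation of the polar monosulfonamide from excess diamine may lower throughput. Fallback: one nitrogen is differentiated by protection instead of statistics. From 10 and purchased tert-butyl N-(3-aminopropyl)carbamate F4, with Et3N in CH2Cl2 at 0 °C, sulfonylation should give tert-butyl N-{3-[(2-nitrophenyl)sulfonylamino]propyl}carbamate F5. Treatment of F5 with HCl in dioxane and neutralisation with aqueous Na2CO3 should return to the route at 11.

## Further compounds

F1 | step 8 | tert-butyl N-(4-bromobutyl)-N-[(1S)-3-({3-[(2-nitrophenyl)sulfonylamino]propyl}amino)-3-oxo-1-phenylpropyl]carbamate | BrCCCCN(C(=O)OC(C)(C)C)[C@H](c1ccccc1)CC(=O)NCCCNS(=O)(=O)c1ccccc1[N+](=O)[O-]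
F2 | step 11 | tert-butyl (2S)-9-[2-(diphenoxyphosphoryl)acetyl]-4-oxo-2-phenyl-1,5,9-triazacyclotridecane-1-carboxylate | O=C1C[C@@H](c2ccccc2)N(C(=O)OC(C)(C)C)CCCCN(C(=O)CP(=O)(Oc2ccccc2)Oc2ccccc2)CCCN1
F3 | step 12 | (2S)-2-phenyl-9-(3-phenylprop-2-ynoyl)-1,5,9-triazacyclotridecan-4-one | O=C1C[C@@H](c2ccccc2)NCCCCN(C(=O)C#Cc2ccccc2)CCCN1
F4 | step 5 | tert-butyl N-(3-aminopropyl)carbamate (purchased) | NCCCNC(=O)OC(C)(C)C
F5 | step 5 | tert-butyl N-{3-[(2-nitrophenyl)sulfonylamino]propyl}carbamate | CC(C)(C)OC(=O)NCCCNS(=O)(=O)c1ccccc1[N+](=O)[O-]
A1 | alternative 1 | (Z)-(2-bromoethenyl)benzene, (Z)-β-bromostyrene | Br/C=C\c1ccccc1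
A2 | alternative 1 | tert-butyl (2S)-4-oxo-2-phenyl-9-[(2Z)-3-phenylprop-2-enoyl]-1,5,9-triazacyclotridecane-1-carboxylate (same structure as 18) | O=C1C[C@@H](c2ccccc2)N(C(=O)OC(C)(C)C)CCCCN(C(=O)/C=C\c2ccccc2)CCCN1
A3 | alternative 2 | (4S)-1-(3-aminopropyl)-4-phenyl-1,5-diazonan-2-one | O=C1C[C@@H](c2ccccc2)NCCCCN1CCCN
A4 | alternative 2 | (2S)-2-phenyl-1,5,9-triazacyclotridecan-4-one | O=C1C[C@@H](c2ccccc2)NCCCCNCCCN1
A5 | alternative 3 | tert-butyl N-(4-aminobutyl)-N-(3-{(tert-butoxycarbonyl)[(2E)-3-phenylprop-2-enoyl]amino}propyl)carbamate | NCCCCN(C(=O)OC(C)(C)C)CCCN(C(=O)OC(C)(C)C)C(=O)/C=C/c1ccccc1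
A6 | alternative 3 | di-tert-butyl (2S)-4-oxo-2-phenyl-1,5,9-triazacyclotridecane-5,9-dicarboxylate | O=C1C[C@@H](c2ccccc2)NCCCCN(C(=O)OC(C)(C)C)CCCN1C(=O)OC(C)(C)C
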